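All runs were computed from invented constants; noise was put on by code.

**Red's slowing.** The red run, with 5 µM of free enzyme, gains 2.7 percentage points of target from 4.00 h to 8.00 h but 2 points, less, from 8.00 h to 12.0 h. Its target then stands at 7.5%. With a scatter of 0.3 points this is a hint, but it is read here as a race (kinetic control) rather than a balance: something stops target being made.

in all of them: starting material 0.10 M
- green: second substrate 0.12 M; free enzyme 10 µM; the very flask that is asked about, followed so far
- red: second substrate 0.12 M; free enzyme 5 µM; run made earlier
- flask: second substrate 0.120 M; free enzyme 10 µM; time 8.0 d

| run | time / h | target / % |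
|---|---|---|
| green | 20.0 | 22.3 |
| green | 40.0 | 37.4 |
| green | 60.0 | 45.7 |
| green | 72.0 | 48.3 |
| green | 96.0 | 51.7 |
| green | 120 | 53.2 |
| red | 1.00 | 0.4 |
| red | 1.50 | 0.8 |
| red | 2.50 | 1.6 |
| red | 4.00 | 2.8 |
| red | 8.00 | 5.5 |
| red | 12.0 | 7.5 |

(readings scatter by 0.3 percentage points)

- ash: change nothing and wait 4.0 d more
- cedar: at 8.0 d take out 90% of the first product then present, then wait 4.0 d
- birch: at 8.0 d add free enzyme, 100% of the amount charged, then wait 4.0 d
- maple: at 8.0 d add second substrate, 50.0% of the amount charged, then wait 4.0 d

* target, in percent of the starting material first charged, at 8.0 d
* the option that brings most further target ("none" if no option brings more than 2 percentage points) (ash / cedar / birch / maple / none)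
* target present, in percent of the starting material first charged, after ash
* target present, in percent of the starting material first charged, after cedar

- what is added takes up no volume worth counting

**Two times.** The fill time is the time the enzyme charge would need to turn the charged starting material into target at its starting pace. Red's gain from 1.00 h to 4.00 h, scaled to 10 µM of enzyme on the assumption that pace follows enzyme, gives 62.5 h. Green's last equal spans gain 3.4 points, then 1.5 points. Continuing that shrinkage puts the plateau at 54.4%. The stop time is the time constant of whatever competes with target-making. If two first-order paths race, target's share is the stop time over the sum of both times, so this plateau gives 74.5 h.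

**The reckoning.** Together the two times give a time constant of 34.0 h, and 8.0 d is 5.65 of these. This flask should therefore stand near 54.4% at 8.0 d, and ash should add little. Birch brings the fill time to 31.3 h, while ash, cedar and maple leave the enzyme charge as it is. If what competes consumes starting material, this reckoning leaves 0.353% of it in this flask at 8.0 d. If the competing loss falls on the enzyme instead, starting material can remain at 8.0 d, and birch puts new enzyme on it. The readings show target and not starting material, so they do not tell these two cases apart, and birch is picked here as a bet on the second, with its gain unsized.

**The result.** The forecast, for which the flattening looks like “a true equilibrium”, gives 54.8% at 8.0 d, 55% after ash and 68.8% after cedar, and names cedar. The flask gives 54.5%, 54.7% after ash and 54.9% after cedar, and the best option is birch, with a gain of 7.1 points. At 96.0 h this flask holds 33.9% uncatalysed product, in percent of the starting material charged, and 83.2% of the catalyst charged is spent catalyst. At 192 h, which is 2.58 stop times of 74.5 h, 7.84% of the starting material charged is still there and spent catalyst stands at 98.6%.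

    starting material + second substrate → uncatalysed product (k = 3.50 × 10⁻⁵ M⁻¹ s⁻¹)
    loaded enzyme + first product → spent catalyst (k = 6.60 × 10⁻⁴ M⁻¹ s⁻¹)
    second substrate + loaded enzyme ⇌ second complex (K = 50.0 M⁻¹, k = 10.0 M⁻¹ s⁻¹)
    first complex ⇌ loaded enzyme + first product (K = 0.230 M, k = 3.60 s⁻¹)
    second complex → free enzyme + target (k = 0.0480 s⁻¹)
    starting material + free enzyme ⇌ first complex (K = 61.0 M⁻¹, k = 2.80 M⁻¹ s⁻¹)

**Second flask.** In the neighbour flask with 2.5 × 10⁻⁶ M of free enzyme, the fill time becomes 250 h. Holding the stop time at 74.5 h, target's share is 23.0%. The computed neighbour gives 25.5%, with 61.1% uncatalysed product.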